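**Route outline**

- The retrosynthesis first cuts the two prenyl C–C bonds, C4a–CH2 and C8–CH2. The quaternary C4a (shared by the pyran ring and the carbocycle) is ortho to O5, which is flanked on its other side by the chelating C6 ketone, and C8 is ortho to O7. Each prenyl group is therefore the [3,3] image of a 1,1-dimethylallyl ether on a flat, achiral 6-isovaleryl-2,2-dimethylchromene.
- Further cuts are the two O–CMe2 ether bonds (back to a 5,7-dihydroxychromene), then the pyran ring (O1–C2 and C4–C4a, from a para propargyl ether), then the aryl–acyl bond.
- Forward, the carbocycle is bought as phloroglucinol and acylated. The pyran ring is closed next, still on the aromatic stage, by a propargyl Claisen/electrocyclisation cascade. Both remaining hydroxyls then become 1,1-dimethylallyl ethers by way of their propargyl ethers.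
- The last step moves both allyl groups from oxygen to carbon, first to C8 and then to C4a with dearomatisation. No ring closes in it.
- The single stereocentre, (S)-C4a, is created in that last shift under control of a chiral bisoxazoline ligand on divalent copper. Nothing earlier is chiral.

Key step: step 6

Numbering: chromene numbering is used throughout (O1, C2 with the gem-dimethyl group, C3=C4, ring-fusion carbons C4a and C8a, C5 to C8 in the carbocycle).

Assumption: the sense of induction of the copper bisoxazoline catalyst on this substrate cannot be predicted with certainty; the ligand enantiomer is not assigned in advance, and a pilot run would show which one gives the (4aS) product.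

**Route**

Step 1
Reactants: 1 phloroglucinol; 2 isovaleryl chloride (3-methylbutanoyl chloride)
Product: 3 1-(2,4,6-trihydroxyphenyl)-3-methylbutan-1-one (phlorisovalerophenone)
Conditions: AlCl3 (4 equiv), PhNO2, rt → 65 °C; then ice, aq HCl
Reagents that add atoms: none
Why: Friedel-Crafts acylation, in which all ring carbons of the symmetric triol are equivalent and strongly nucleophilic, and the first aryl ketone, held as an aluminium chelate, deactivates the ring so that acylation should stop at the monoketone.

Step 2
Reactants: 3 phlorisovalerophenone; 4 3-chloro-3-methylbut-1-yne
Product: 5 1-[2,6-dihydroxy-4-(2-methylbut-3-yn-2-yloxy)phenyl]-3-methylbutan-1-one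
Conditions: 4 (1.1 equiv), CuCl2·2H2O (1 mol%), DBU (1.2 equiv), MeCN, 0 °C
Reagents that add atoms: none
Why: Copper-catalysed propargylic etherification of a phenol with a tertiary propargyl chloride, in which the hydroxyl para to the ketone is the most acidic and the only one not held in a hydrogen bond to the carbonyl, so one equivalent of 4 at 0 °C should etherify it alone.

Step 3
Reactants: 5 the para propargyl ether
Product: 8 1-(5,7-dihydroxy-2,2-dimethyl-2H-chromen-6-yl)-3-methylbutan-1-one, via allenylphenol 6 (not isolated), via ortho-quinone methide 7 (not isolated)
Conditions: xylene, 140 °C, N2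
Reagents that add atoms: none
Why: Aryl propargyl ether Claisen cascade, in which the [3,3] shift to either of the two symmetry-equivalent ortho carbons and enolisation give 6, a 1,5-hydrogen shift from the newly freed, non-chelated hydroxyl gives 7, and oxa-6π electrocyclisation closes the pyran ring on the oxygen that carried the ether, so a single chromene is expected.

Step 4
Reactants: 8 the dihydroxychromene; 4 3-chloro-3-methylbut-1-yne
Product: 9 1-[2,2-dimethyl-5,7-bis(2-methylbut-3-yn-2-yloxy)-2H-chromen-6-yl]-3-methylbutan-1-one
Conditions: 4 (5 equiv), CuCl2·2H2O (5 mol%), DBU (5 equiv), MeCN, 0 °C → 20 °C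
Reagents that add atoms: none
Why: The same copper-catalysed propargylic etherification, driven with excess chloride and DBU so that both hydrogen-bonded hydroxyls are deprotonated and alkylated on oxygen, while the temperature stays far below that of a propargyl Claisen shift to C8.

Step 5
Reactants: 9 the bis(propargyl ether)
Product: 10 1-[2,2-dimethyl-5,7-bis(2-methylbut-3-en-2-yloxy)-2H-chromen-6-yl]-3-methylbutan-1-one
Conditions: H2 (1 atm, stopped at 2 equiv), Pd/CaCO3 poisoned with Pb(OAc)2 (Lindlar catalyst), quinoline, EtOAc, 0 °C; concentrated below 20 °C and used at once
Reagents that add atoms: none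
Why: Lindlar semihydrogenation, in which the poisoned palladium surface binds the terminal alkynes far more strongly than the monosubstituted alkenes formed or the hindered styrene-type C3=C4 bond, so uptake should stop at the bis(allyl ether), which is kept cold because it is Claisen-labile.

Step 6
Reactants: 10 the bis(1,1-dimethylallyl ether)
Product: 12 (4aS)-7-hydroxy-2,2-dimethyl-4a,8-bis(3-methylbut-2-en-1-yl)-6-(3-methylbutanoyl)-2H-chromen-5(4aH)-one, via C8-prenyl phenol 11 (not isolated)
Conditions: Cu(OTf)2 (20 mol%), tBu-box [2,2'-(propane-2,2-diyl)bis(4-tert-butyl-4,5-dihydrooxazole), 22 mol%; enantiomer chosen for the (4aS) configuration of 12], 4 Å MS, CH2Cl2, −40 °C → 0 °C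
Reagents that add atoms: none
Why: Proposed new method: the divalent copper bisoxazoline complex binds the ketone oxygen together with one neighbouring ether oxygen, which polarises that O–CMe2 bond, and two [3,3] shifts follow: the O7 ether first delivers its CH2 terminus to the unsubstituted C8 and enolisation gives phenol 11, then the O5 ether delivers its CH2 terminus through a chair transition state to C4a, which dearomatises the carbocycle and gives the C5 ketone of 12 directly in the tautomer of the target. The closest known reaction type is the enantioselective dearomative ortho-Claisen rearrangement of allyl 2-naphthyl ethers that carry a chelating carbonyl group next to the ether oxygen, catalysed by chiral divalent copper complexes, together with the thermal Claisen rearrangement of aryl 1,1-dimethylallyl ethers; new here are the tertiary allyl group, the acylphloroglucinol ring and the pairing of two shifts. No ring is closed, so no closure mode is at issue. The only stereocentre, C4a, arises in the second shift, and its configuration is set by the tert-butyl groups of the C2-symmetric ligand, which shield one face of the planar chelate formed by the C6 carbonyl oxygen, O5 and copper, so that the dimethylallyl group can swing across one arene face only. The step needs the aromatic shift to precede the dearomatising one (in the dienone the O7 group could only move to C6), which the less hindered O7 site, the free C8–H terminus and the styrene conjugation that a shift to C4a must give up should secure, and it needs concerted migration in place of ionisation of the tertiary ethers, for which the low temperature, the non-polar solvent and the sieves as acid trap are chosen. Regiochemistry is fixed by the tether, because the other ortho carbon of both ethers is the acyl-bearing, electron-poor C6, and the vinylogous ester and β-triketone stabilisation of 12 should keep the product from reverting.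

**Compound list**

1 | phloroglucinol | Oc1cc(O)cc(O)c1 | starting material
2 | isovaleryl chloride | CC(C)CC(=O)Cl | starting material
3 | 1-(2,4,6-trihydroxyphenyl)-3-methylbutan-1-one | CC(C)CC(=O)c1c(O)cc(O)cc1O | intermediate
4 | 3-chloro-3-methylbut-1-yne | CC(C)(Cl)C#C | starting material
5 | 1-[2,6-dihydroxy-4-(2-methylbut-3-yn-2-yloxy)phenyl]-3-methylbutan-1-one | CC(C)CC(=O)c1c(O)cc(OC(C)(C)C#C)cc1O | intermediate
6 | 1-[2,4,6-trihydroxy-3-(3-methylbuta-1,2-dien-1-yl)phenyl]-3-methylbutan-1-one | CC(C)CC(=O)c1c(O)cc(O)c(C=C=C(C)C)c1O | intermediate (not isolated)
7 | 3,5-dihydroxy-4-(3-methylbutanoyl)-6-(3-methylbut-2-enylidene)cyclohexa-2,4-dien-1-one | CC(C)CC(=O)C1=C(O)C(=CC=C(C)C)C(=O)C=C1O | intermediate (not isolated)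
8 | 1-(5,7-dihydroxy-2,2-dimethyl-2H-chromen-6-yl)-3-methylbutan-1-one | CC(C)CC(=O)c1c(O)cc2OC(C)(C)C=Cc2c1O | intermediate
9 | 1-[2,2-dimethyl-5,7-bis(2-methylbut-3-yn-2-yloxy)-2H-chromen-6-yl]-3-methylbutan-1-one | CC(C)CC(=O)c1c(OC(C)(C)C#C)cc2OC(C)(C)C=Cc2c1OC(C)(C)C#C | intermediate
10 | 1-[2,2-dimethyl-5,7-bis(2-methylbut-3-en-2-yloxy)-2H-chromen-6-yl]-3-methylbutan-1-one | CC(C)CC(=O)c1c(OC(C)(C)C=C)cc2OC(C)(C)C=Cc2c1OC(C)(C)C=C | intermediate
11 | 1-[7-hydroxy-2,2-dimethyl-5-(2-methylbut-3-en-2-yloxy)-8-(3-methylbut-2-en-1-yl)-2H-chromen-6-yl]-3-methylbutan-1-one | CC(C)CC(=O)c1c(O)c(CC=C(C)C)c2OC(C)(C)C=Cc2c1OC(C)(C)C=C | intermediate (not isolated)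
12 | (4aS)-7-hydroxy-2,2-dimethyl-4a,8-bis(3-methylbut-2-en-1-yl)-6-(3-methylbutanoyl)-2H-chromen-5(4aH)-one (CNP0111062.2) | CC(C)=CCC1=C2OC(C)(C)C=C[C@]2(CC=C(C)C)C(=O)C(C(=O)CC(C)C)=C1O | target

**Step count and risks**

Total step count: 6. Longest linear sequence: 6 steps (1 → 3 → 5 → 8 → 9 → 10 → 12); 2 and 4 are purchased.

Steps most likely to fail:

Step 6. Three processes may defeat it. The dearomatising shift of the O5 ether may overtake the aromatic shift of the O7 ether, after which the remaining allyl group can reach only C6. Copper may be held by the phenol of 11 or by the acidic triketone product instead of the carbonyl/O5 chelate, so that turnover and facial control fall. The tertiary ethers may ionise and give racemic or cleaved material. The fallback uses known chemistry, sets out from 10 and comes back at 12, and answers the loss of enantiocontrol rather than the order of the shifts. Compound 10 is heated without catalyst in toluene at 80–100 °C, a thermal aromatic Claisen rearrangement of 1,1-dimethylallyl aryl ethers, which also dearomatises when the ortho carbon is substituted. This should give racemic 7-hydroxy-2,2-dimethyl-4a,8-bis(3-methylbut-2-en-1-yl)-6-(3-methylbutanoyl)-2H-chromen-5(4aH)-one F1. The enantiomers are then separated by preparative HPLC on a polysaccharide-based chiral stationary phase, and the (4aS) fraction is 12.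

Step 4. Etherification of two hindered, hydrogen-bonded hydroxyls on either side of the ketone may stall at the mono-ether or be diverted to alkylation at C8. The fallback sets out from 8 and comes back at 10. Compound 8 is treated with tert-butyl 2-methylbut-3-en-2-yl carbonate and Pd(PPh3)4 (zerovalent palladium) in THF at 0 °C. This is a Tsuji-Trost O-allylation in which the phenoxide attacks the more substituted end of the π-allyl complex. It gives the bis(1,1-dimethylallyl) ether 10 directly, so 9 and the semihydrogenation of step 5 are bypassed.

Step 2. Site selectivity may be lost through etherification of a hydrogen-bonded ortho hydroxyl or of two hydroxyls. The fallback sets out from 3 and comes back at 8. Compound 3 is condensed with 3-methylbut-2-enal under ethylenediammonium diacetate (or pyridine) catalysis with heating. Knoevenagel condensation at a ring carbon followed by oxa-6π electrocyclisation gives chromene 8 in one operation, with no ether intermediate and no step 3. Because either flanking oxygen can close the ring in this mode, the isomer 1-(5,7-dihydroxy-2,2-dimethyl-2H-chromen-8-yl)-3-methylbutan-1-one F2 must be removed by chromatography.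

Further compounds
F1 | step 6 | racemic 7-hydroxy-2,2-dimethyl-4a,8-bis(3-methylbut-2-en-1-yl)-6-(3-methylbutanoyl)-2H-chromen-5(4aH)-one | CC(C)=CCC1=C2OC(C)(C)C=CC2(CC=C(C)C)C(=O)C(C(=O)CC(C)C)=C1O
F0 | step 4 | none | none
F2 | step 2 | 1-(5,7-dihydroxy-2,2-dimethyl-2H-chromen-8-yl)-3-methylbutan-1-one | CC(C)CC(=O)c1c(O)cc(O)c2C=CC(C)(C)Oc12
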